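**Retrosynthetic overview**
1. The triene tail is cut at C15=C16 (Horner–Wadsworth–Emmons: dienylphosphonate 38 + aldehyde 34) and at C8–C9 (Wittig of salt 30 on aldehyde 26, then diimide), leaving the bicyclic core 24.
2. Feature used: the γ-lactone (C1, C2, C3, C4, ring O) is cis-fused to the 1,2-dioxane (O1, O2, C3, C4, C5, C6) across C3–C4, so the peroxy-bearing C3 lies next to the oxygen-bearing C4. Cutting C2–C3 gives a C3 peroxycarbenium ion and a ketene silyl acetal carried on the C4 oxygen (22).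
3. 22 comes from methoxy peroxyacetal 18, that is, a C6 hydroperoxide closing onto a C3 aldehyde; the hydroperoxide comes from oxetane 11 by invertive opening with H2O2, which sets C6.
4. 11 comes from asymmetric epoxidation of E-allylic alcohol 7, made from alkyne 3 and (R)-2-methylglycidol 1, which supplies C3–C5 and the C4 stereocentre.
5. Ring order: oxetane (step 7, consumed in step 8), 1,2-dioxane (step 12), γ-lactone (step 16).

Key step: step 16

Remark: atoms carry the target numbering (C1 lactone carbonyl, C2, C3 peroxy CH, C4 lactone-oxygen carbon, C5, C6 peroxy quaternary carbon, C7–C22 chain); hydrogen peroxide is assumed to be used as a dried ethereal solution, and compounds 17–23 are C3 epimer mixtures that converge in step 16.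

**Step 1**
Reactants: 1 (R)-2-methylglycidol
Product: 2 tert-butyl{[(2S)-2-methyloxiran-2-yl]methoxy}diphenylsilane
Conditions: TBDPSCl, imidazole, CH2Cl2, 0 °C → rt
Reagents that add atoms: tert-butyl(chloro)diphenylsilane, CC(C)(C)[Si](Cl)(c1ccccc1)c1ccccc1
Why: Imidazole-mediated silylation of the primary alcohol leaves the epoxide and the quaternary C4 centre untouched (the descriptor changes from R to S only because the silyloxymethyl group gains CIP priority).

**Step 2**
Reactants: 2 tert-butyl{[(2S)-2-methyloxiran-2-yl]methoxy}diphenylsilane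
Product: 3 (2S)-1-[(tert-butyldiphenylsilyl)oxy]-2-methylpent-4-yn-2-ol
Conditions: LiC≡CH·H2NCH2CH2NH2, DMSO, 15 °C → rt; H2O
Reagents that add atoms: lithium acetylide–ethylenediamine complex, [Li+].[C-]#C.NCCN
Why: Epoxide opening by an acetylide (SN2 at the unsubstituted CH2, C5) forms C5–C6 and frees the C4 tertiary alcohol without breaking a bond at C4, so its configuration is that of 1.

**Step 3**
Reactants: 3 (2S)-1-[(tert-butyldiphenylsilyl)oxy]-2-methylpent-4-yn-2-ol
Product: 4 tert-butyl({(2S)-2-methyl-2-[(triethylsilyl)oxy]pent-4-yn-1-yl}oxy)diphenylsilane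
Conditions: TESOTf, 2,6-lutidine, CH2Cl2, −78 → 0 °C
Reagents that add atoms: triethylsilyl trifluoromethanesulfonate, CC[Si](CC)(CC)OS(=O)(=O)C(F)(F)F
Why: Silyl triflate silylation of the tertiary alcohol blocks the C4 oxygen, which would otherwise close a six-membered ether onto C8 in step 7.

**Step 4**
Reactants: 4 tert-butyl({(2S)-2-methyl-2-[(triethylsilyl)oxy]pent-4-yn-1-yl}oxy)diphenylsilane
Product: 7 (2E,5S)-6-[(tert-butyldiphenylsilyl)oxy]-3,5-dimethyl-5-[(triethylsilyl)oxy]hex-2-en-1-ol, via alkenyl(dimethyl)alane 5 (not isolated), via lithium butyl(dimethyl)alkenylalanate 6 (not isolated)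
Conditions: Me3Al, Cp2ZrCl2 (0.25 equiv), CH2Cl2, 0 °C → rt; evaporate; n-BuLi, THF/hexane, −78 °C; (CH2O)n, −78 °C → rt
Reagents that add atoms: trimethylaluminium, C[Al](C)C; paraformaldehyde (as formaldehyde), C=O
Why: Zirconium-catalysed methylalumination (Negishi carboalumination) adds CH3 to C6 and Al to C7 in a syn fashion, and the alanate is hydroxymethylated by formaldehyde with retention, which fixes the E geometry of the trisubstituted allylic alcohol.

**Step 5**
Reactants: 7 (2E,5S)-6-[(tert-butyldiphenylsilyl)oxy]-3,5-dimethyl-5-[(triethylsilyl)oxy]hex-2-en-1-ol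
Product: 8 [(2S,3S)-3-{(2S)-3-[(tert-butyldiphenylsilyl)oxy]-2-methyl-2-[(triethylsilyl)oxy]propyl}-3-methyloxiran-2-yl]methanol
Conditions: Ti(Oi-Pr)4 (10 mol %), L-(+)-diethyl tartrate (12 mol %), t-BuOOH (decane), 4 Å MS, CH2Cl2, −20 °C
Reagents that add atoms: tert-butyl hydroperoxide, CC(C)(C)OO
Why: Sharpless asymmetric epoxidation of this geraniol-type E allylic alcohol is reagent-controlled, L-(+)-tartrate delivering oxygen to the face that gives the (2S,3S)-epoxy alcohol (C6 S, C7 S) irrespective of the remote C4 centre.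

**Step 6**
Reactants: 8 [(2S,3S)-3-{(2S)-3-[(tert-butyldiphenylsilyl)oxy]-2-methyl-2-[(triethylsilyl)oxy]propyl}-3-methyloxiran-2-yl]methanol
Product: 9 (3R,5S)-6-[(tert-butyldiphenylsilyl)oxy]-3,5-dimethyl-5-[(triethylsilyl)oxy]hexane-1,3-diol
Conditions: Red-Al, THF, 0 °C → rt; aq. Rochelle salt
Reagents that add atoms: none
Why: Hydride is delivered intramolecularly from the C8 alkoxyaluminate to C7 (regioselective Red-Al opening of a 2,3-epoxy alcohol), which gives the 1,3-diol and leaves the C6–O bond and its configuration intact.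

**Step 7**
Reactants: 9 (3R,5S)-6-[(tert-butyldiphenylsilyl)oxy]-3,5-dimethyl-5-[(triethylsilyl)oxy]hexane-1,3-diol
Product: 11 (2R)-2-{(2S)-3-[(tert-butyldiphenylsilyl)oxy]-2-methyl-2-[(triethylsilyl)oxy]propyl}-2-methyloxetane, via primary tosylate 10 (not isolated)
Conditions: n-BuLi (1.0 equiv), THF, 0 °C; TsCl (1.0 equiv), 0 °C; KOt-Bu (1.5 equiv), 0 → 45 °C
Reagents that add atoms: none
Why: The primary alkoxide is sulfonylated selectively and the C6 tertiary alkoxide then closes the oxetane by 4-exo-tet Williamson displacement at C8, with no bond to C6 or C4 being broken.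

**Step 8**
Reactants: 11 (2R)-2-{(2S)-3-[(tert-butyldiphenylsilyl)oxy]-2-methyl-2-[(triethylsilyl)oxy]propyl}-2-methyloxetane
Product: 12 (3S,5S)-6-[(tert-butyldiphenylsilyl)oxy]-3-hydroperoxy-3,5-dimethyl-5-[(triethylsilyl)oxy]hexan-1-ol
Conditions: H2O2 (dry Et2O solution, 10 equiv), TMSOTf (0.3 equiv), Et2O, −78 → −20 °C
Reagents that add atoms: hydrogen peroxide, OO
Why: Lewis-acid-mediated opening of a 2,2-disubstituted oxetane by hydrogen peroxide takes place at the more substituted carbon in an SN2-like manner with inversion, which converts (6R)-11 into the (6S)-hydroperoxide and frees the C8 alcohol.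

**Step 9**
Reactants: 12 (3S,5S)-6-[(tert-butyldiphenylsilyl)oxy]-3-hydroperoxy-3,5-dimethyl-5-[(triethylsilyl)oxy]hexan-1-ol
Product: 13 tert-butyl{[(2S,4S)-6-[(2-methoxypropan-2-yl)oxy]-4-[(2-methoxypropan-2-yl)peroxy]-2,4-dimethyl-2-[(triethylsilyl)oxy]hexyl]oxy}diphenylsilane
Conditions: 2-methoxypropene (6 equiv), PPTS (5 mol %), CH2Cl2, 0 °C
Reagents that add atoms: 2-methoxypropene, COC(C)=C
Why: Acid-catalysed addition of the hydroperoxide and of the primary alcohol to the enol ether gives a peroxyketal and a mixed ketal, which mask the OOH group that would not survive the oxidation at C3.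

**Step 10**
Reactants: 13 tert-butyl{[(2S,4S)-6-[(2-methoxypropan-2-yl)oxy]-4-[(2-methoxypropan-2-yl)peroxy]-2,4-dimethyl-2-[(triethylsilyl)oxy]hexyl]oxy}diphenylsilane
Product: 14 (2S,4S)-6-[(2-methoxypropan-2-yl)oxy]-4-[(2-methoxypropan-2-yl)peroxy]-2,4-dimethylhexane-1,2-diol
Conditions: TBAF (3 equiv), THF, rt
Reagents that add atoms: none
Why: Fluoride-mediated desilylation removes both silyl ethers while the base-stable ketal and peroxyketal stay in place.

**Step 11**
Reactants: 14 (2S,4S)-6-[(2-methoxypropan-2-yl)oxy]-4-[(2-methoxypropan-2-yl)peroxy]-2,4-dimethylhexane-1,2-diol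
Product: 15 (2S,4S)-2-hydroxy-6-[(2-methoxypropan-2-yl)oxy]-4-[(2-methoxypropan-2-yl)peroxy]-2,4-dimethylhexanal
Conditions: SO3·pyridine, DMSO, i-Pr2NEt, CH2Cl2, 0 °C; crude product used at once
Reagents that add atoms: none
Why: Parikh–Doering oxidation converts the primary alcohol into the aldehyde under non-acidic conditions that spare the acid-labile ketals, the tertiary C4 alcohol being inert.

**Step 12**
Reactants: 15 (2S,4S)-2-hydroxy-6-[(2-methoxypropan-2-yl)oxy]-4-[(2-methoxypropan-2-yl)peroxy]-2,4-dimethylhexanal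
Product: 18 (4S,6S)-6-(2-hydroxyethyl)-3-methoxy-4,6-dimethyl-1,2-dioxan-4-ol (C3 epimers), via hydroperoxy aldehyde 16 (not isolated), via dioxan-3-ol 17 (not isolated)
Conditions: p-TsOH·H2O (10 mol %), MeOH, 0 °C → rt
Reagents that add atoms: methanol, CO
Why: Acidic methanolysis removes both methoxypropyl groups, the freed C6 hydroperoxide adds to the C3 aldehyde to close the six-membered peroxyhemiacetal, and acetal exchange replaces its hydroxyl by methoxy, the configuration at C3 being immaterial because it is erased in step 16.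

**Step 13**
Reactants: 18 (4S,6S)-6-(2-hydroxyethyl)-3-methoxy-4,6-dimethyl-1,2-dioxan-4-ol
Product: 19 (4S,6S)-6-{2-[(tert-butyldiphenylsilyl)oxy]ethyl}-3-methoxy-4,6-dimethyl-1,2-dioxan-4-ol (C3 epimers)
Conditions: TBDPSCl (1.1 equiv), imidazole, DMF, 0 °C
Reagents that add atoms: tert-butyl(chloro)diphenylsilane, CC(C)(C)[Si](Cl)(c1ccccc1)c1ccccc1
Why: Silylation with the bulky chlorosilane is selective for the primary C8 alcohol over the tertiary C4 alcohol.

**Step 14**
Reactants: 19 (4S,6S)-6-{2-[(tert-butyldiphenylsilyl)oxy]ethyl}-3-methoxy-4,6-dimethyl-1,2-dioxan-4-ol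
Product: 20 (4S,6S)-6-{2-[(tert-butyldiphenylsilyl)oxy]ethyl}-3-methoxy-4,6-dimethyl-1,2-dioxan-4-yl acetate (C3 epimers)
Conditions: Ac2O, DMAP (1 equiv), pyridine, rt → 40 °C
Reagents that add atoms: acetic anhydride, CC(=O)OC(C)=O
Why: DMAP-catalysed acylation esterifies the tertiary alcohol, and pyridine as the only base keeps the base-sensitive C3–H of the peroxyacetal (Kornblum–DeLaMare-type cleavage) out of danger.

**Step 15**
Reactants: 20 (4S,6S)-6-{2-[(tert-butyldiphenylsilyl)oxy]ethyl}-3-methoxy-4,6-dimethyl-1,2-dioxan-4-yl acetate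
Product: 22 (4S,6S)-4-({1-[(tert-butyldimethylsilyl)oxy]ethenyl}oxy)-6-{2-[(tert-butyldiphenylsilyl)oxy]ethyl}-3-methoxy-4,6-dimethyl-1,2-dioxane (C3 epimers), via lithium enolate 21 (not isolated)
Conditions: TBSCl (1.5 equiv), DMPU, THF, −78 °C, LDA (1.2 equiv) added last; pentane, filtration, no aqueous work-up; used crude
Reagents that add atoms: tert-butyl(chloro)dimethylsilane, CC(C)(C)[Si](C)(C)Cl
Why: Kinetic deprotonation of the acetate with LDA in the presence of TBSCl and DMPU traps the lithium enolate on oxygen as soon as it forms (internal quench, as known for ester enolates), so that it has no time to attack the O–O bond.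

**Step 16**
Reactants: 22 (4S,6S)-4-({1-[(tert-butyldimethylsilyl)oxy]ethenyl}oxy)-6-{2-[(tert-butyldiphenylsilyl)oxy]ethyl}-3-methoxy-4,6-dimethyl-1,2-dioxane
Product: 24 (3S,4S,6S)-peroxylactone: 1,2-dioxane cis-fused across C3–C4 to the γ-lactone and carrying 4-methyl plus 6-methyl plus 6-[2-(tert-butyldiphenylsilyloxy)ethyl], via peroxycarbenium triflate 23 (not isolated)
Conditions: TMSOTf (1.0 equiv), 2,6-di-tert-butyl-4-methylpyridine (0.3 equiv), CH2Cl2 (0.005 M), −78 °C; Et3N, then aq. NaHCO3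
Reagents that add atoms: none
Why: Proposed new method: TMSOTf abstracts the C3 methoxy group of either epimer of 22 as TMSOMe, and the resulting secondary peroxycarbenium ion 23 is captured by the CH2 terminus (C2) of the ketene silyl acetal on the C4 oxygen, after which loss of the TBS group to triflate unveils the lactone carbonyl. The closest known reaction type is the intermolecular Mukaiyama-type addition of silyl ketene acetals to peroxycarbenium ions generated from 3-alkoxy-1,2-dioxolanes and -dioxanes with silyl triflates; the tethered variant that closes a five-membered lactone has not been shown. The γ-lactone closes in a 5-(enolendo)-exo-trig mode, formally the less favourable enolate mode but the one that operates in aldol closures of 1,4-dicarbonyls and of α-acyloxy ketones to butenolides, and here rotation about the O–C1 bond of the neutral ketene acetal can bring its π face over C3 in an early transition state between a strong nucleophile and a strong electrophile. The new stereocentre C3 is controlled by the tether: the two-atom O–C1 link can only reach the face of C3 syn to the C4 oxygen, so the cis ring fusion and the 3S configuration follow from C4 (S), and both C3 epimers of 22 converge through the planar cation. The step needs ionisation of the exocyclic C3–OMe bond in preference to ring C3–O2 cleavage or O–O heterolysis, which the hard, oxophilic silyl triflate acting on the less hindered methoxy oxygen at −78 °C should secure, and it needs intramolecular capture to outrun protodesilylation and intermolecular coupling, for which high dilution and a hindered pyridine base are used. The dioxane ring, the configured C6 and the C8 silyl ether are spectators.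

**Step 17**
Reactants: 24 (3S,4S,6S)-peroxylactone with C8 OTBDPS
Product: 25 (3S,4S,6S)-peroxylactone with free C8 alcohol [6-(2-hydroxyethyl)]
Conditions: HF·pyridine, pyridine, THF, 0 °C → rt
Reagents that add atoms: none
Why: Buffered HF·pyridine cleaves the primary silyl ether without the basic conditions that could open the β-peroxy lactone by retro-oxa-Michael reaction.

**Step 18**
Reactants: 25 (3S,4S,6S)-peroxylactone with free C8 alcohol
Product: 26 (3S,4S,6R)-peroxylactone C8 aldehyde [6-(2-oxoethyl)]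
Conditions: Dess–Martin periodinane, NaHCO3, CH2Cl2, 0 °C → rt; used at once
Reagents that add atoms: none
Why: Buffered Dess–Martin oxidation gives the β-peroxy aldehyde under neutral conditions and does not touch the peroxide or the lactone.

**Step 19**
Reactants: 27 7-bromoheptan-1-ol
Product: 28 7-bromoheptanal
Conditions: TEMPO (10 mol %), PhI(OAc)2 (1.1 equiv), CH2Cl2, rt
Reagents that add atoms: none
Why: TEMPO-catalysed oxidation with PhI(OAc)2 stops cleanly at the aldehyde and leaves the alkyl bromide intact.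

**Step 20**
Reactants: 28 7-bromoheptanal
Product: 29 7-bromo-1,1-dimethoxyheptane
Conditions: HC(OMe)3, p-TsOH·H2O (1 mol %), MeOH, rt
Reagents that add atoms: trimethyl orthoformate, COC(OC)OC
Why: Acid-catalysed acetalisation with trimethyl orthoformate as water scavenger masks the aldehyde for the ylide chemistry.

**Step 21**
Reactants: 29 7-bromo-1,1-dimethoxyheptane
Product: 30 (7,7-dimethoxyheptyl)triphenylphosphonium bromide
Conditions: PPh3, NaHCO3 (cat.), MeCN, reflux
Reagents that add atoms: triphenylphosphine, c1ccc(cc1)P(c1ccccc1)c1ccccc1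
Why: SN2 quaternisation of triphenylphosphine by the primary bromide gives the Wittig salt, the hydrogen carbonate keeping traces of HBr from cleaving the acetal.

**Step 22**
Reactants: 26 (3S,4S,6R)-peroxylactone C8 aldehyde; 30 (7,7-dimethoxyheptyl)triphenylphosphonium bromide
Product: 32 (8Z)-alkene: peroxylactone with C7H2–C8H=C9H–(CH2)5–C15H(OMe)2 side chain, via phosphonium ylide 31 (not isolated)
Conditions: 30 (1.3 equiv), NaHMDS (1.2 equiv), THF, −78 → 0 °C; then 26, −78 → −20 °C
Reagents that add atoms: none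
Why: Wittig olefination with the pre-formed non-stabilised ylide (no excess base) at low temperature joins C8 to C9 faster than the ylide can deprotonate C7 or C2, and the Z geometry is of no consequence.

**Step 23**
Reactants: 32 (8Z)-alkene C15 dimethyl acetal
Product: 33 peroxylactone with saturated C7–C14 chain and C15 dimethyl acetal
Conditions: KO2C–N=N–CO2K (excess, in portions), AcOH, MeOH/CH2Cl2, rt
Reagents that add atoms: none
Why: Diimide generated in situ transfers hydrogen syn to the isolated C8=C9 double bond only and, unlike catalytic hydrogenation, leaves the O–O bond intact.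

**Step 24**
Reactants: 33 peroxylactone C15 dimethyl acetal
Product: 34 peroxylactone C15 aldehyde [6-(9-oxononyl)]
Conditions: p-TsOH·H2O (cat.), acetone/H2O (10:1), rt
Reagents that add atoms: water, O
Why: Acid-catalysed hydrolysis of the dimethyl acetal releases the C15 aldehyde under conditions to which the peroxide and the lactone are stable.

**Step 25**
Reactants: 35 (2E,4E)-hepta-2,4-dienal
Product: 36 (2E,4E)-hepta-2,4-dien-1-ol
Conditions: NaBH4, CeCl3·7H2O, MeOH, 0 °C
Reagents that add atoms: none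
Why: Luche reduction gives clean 1,2-reduction of the dienal without touching the diene.

**Step 26**
Reactants: 36 (2E,4E)-hepta-2,4-dien-1-ol
Product: 37 (2E,4E)-1-bromohepta-2,4-diene
Conditions: PBr3 (0.4 equiv), Et2O, −10 °C
Reagents that add atoms: phosphorus tribromide, BrP(Br)Br
Why: PBr3 converts the primary dienylic alcohol into the bromide, the conjugated primary isomer being the thermodynamically favoured allylic bromide.

**Step 27**
Reactants: 37 (2E,4E)-1-bromohepta-2,4-diene
Product: 38 diethyl [(2E,4E)-hepta-2,4-dien-1-yl]phosphonate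
Conditions: P(OEt)3, neat, 120 °C
Reagents that add atoms: triethyl phosphite, CCOP(OCC)OCC
Why: Michaelis–Arbuzov reaction of the primary allylic bromide with triethyl phosphite gives the phosphonate with the E,E-diene preserved.

**Step 28**
Reactants: 34 peroxylactone C15 aldehyde; 38 diethyl [(2E,4E)-hepta-2,4-dien-1-yl]phosphonate
Product: 40 target CNP0229098.1, via lithiated phosphonate 39 (not isolated)
Conditions: 38 (1.5 equiv), n-BuLi (1.4 equiv), THF, −78 °C; then 34, −78 °C → rt
Reagents that add atoms: none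
Why: Horner–Wadsworth–Emmons olefination: the lithiated allylic phosphonate adds through its α-carbon to the aldehyde and the adduct eliminates on warming to give the conjugated C15=C16 double bond with the E geometry favoured by reversible addition, the pre-formed anion leaving no free base that could open the peroxylactone.

**Compound list**
1 | (R)-2-methylglycidol | OC[C@]1(C)CO1 | starting material
2 | tert-butyl{[(2S)-2-methyloxiran-2-yl]methoxy}diphenylsilane | CC(C)(C)[Si](c1ccccc1)(c1ccccc1)OC[C@]1(C)CO1 | intermediate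
3 | (2S)-1-[(tert-butyldiphenylsilyl)oxy]-2-methylpent-4-yn-2-ol | C#CC[C@](C)(O)CO[Si](c1ccccc1)(c1ccccc1)C(C)(C)C | intermediate
4 | tert-butyl({(2S)-2-methyl-2-[(triethylsilyl)oxy]pent-4-yn-1-yl}oxy)diphenylsilane | C#CC[C@](C)(O[Si](CC)(CC)CC)CO[Si](c1ccccc1)(c1ccccc1)C(C)(C)C | intermediate
5 | dimethyl{(1E,4S)-5-[(tert-butyldiphenylsilyl)oxy]-2,4-dimethyl-4-[(triethylsilyl)oxy]pent-1-en-1-yl}alane | C[Al](C)/C=C(\C)C[C@](C)(O[Si](CC)(CC)CC)CO[Si](c1ccccc1)(c1ccccc1)C(C)(C)C | intermediate
6 | lithium butyl(dimethyl){(1E,4S)-5-[(tert-butyldiphenylsilyl)oxy]-2,4-dimethyl-4-[(triethylsilyl)oxy]pent-1-en-1-yl}alanate | [Li+].CCCC[Al-](C)(C)/C=C(\C)C[C@](C)(O[Si](CC)(CC)CC)CO[Si](c1ccccc1)(c1ccccc1)C(C)(C)C | intermediate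
7 | (2E,5S)-6-[(tert-butyldiphenylsilyl)oxy]-3,5-dimethyl-5-[(triethylsilyl)oxy]hex-2-en-1-ol | OC/C=C(\C)C[C@](C)(O[Si](CC)(CC)CC)CO[Si](c1ccccc1)(c1ccccc1)C(C)(C)C | intermediate
8 | [(2S,3S)-3-{(2S)-3-[(tert-butyldiphenylsilyl)oxy]-2-methyl-2-[(triethylsilyl)oxy]propyl}-3-methyloxiran-2-yl]methanol | OC[C@@H]1O[C@@]1(C)C[C@](C)(O[Si](CC)(CC)CC)CO[Si](c1ccccc1)(c1ccccc1)C(C)(C)C | intermediate
9 | (3R,5S)-6-[(tert-butyldiphenylsilyl)oxy]-3,5-dimethyl-5-[(triethylsilyl)oxy]hexane-1,3-diol | OCC[C@@](C)(O)C[C@](C)(O[Si](CC)(CC)CC)CO[Si](c1ccccc1)(c1ccccc1)C(C)(C)C | intermediate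
10 | (3R,5S)-6-[(tert-butyldiphenylsilyl)oxy]-3-hydroxy-3,5-dimethyl-5-[(triethylsilyl)oxy]hexyl 4-methylbenzenesulfonate | Cc1ccc(cc1)S(=O)(=O)OCC[C@@](C)(O)C[C@](C)(O[Si](CC)(CC)CC)CO[Si](c1ccccc1)(c1ccccc1)C(C)(C)C | intermediate
11 | (2R)-2-{(2S)-3-[(tert-butyldiphenylsilyl)oxy]-2-methyl-2-[(triethylsilyl)oxy]propyl}-2-methyloxetane | C[C@@]1(CCO1)C[C@](C)(O[Si](CC)(CC)CC)CO[Si](c1ccccc1)(c1ccccc1)C(C)(C)C | intermediate
12 | (3S,5S)-6-[(tert-butyldiphenylsilyl)oxy]-3-hydroperoxy-3,5-dimethyl-5-[(triethylsilyl)oxy]hexan-1-ol | OCC[C@](C)(OO)C[C@](C)(O[Si](CC)(CC)CC)CO[Si](c1ccccc1)(c1ccccc1)C(C)(C)C | intermediate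
13 | tert-butyl{[(2S,4S)-6-[(2-methoxypropan-2-yl)oxy]-4-[(2-methoxypropan-2-yl)peroxy]-2,4-dimethyl-2-[(triethylsilyl)oxy]hexyl]oxy}diphenylsilane | COC(C)(C)OCC[C@](C)(OOC(C)(C)OC)C[C@](C)(O[Si](CC)(CC)CC)CO[Si](c1ccccc1)(c1ccccc1)C(C)(C)C | intermediate
14 | (2S,4S)-6-[(2-methoxypropan-2-yl)oxy]-4-[(2-methoxypropan-2-yl)peroxy]-2,4-dimethylhexane-1,2-diol | COC(C)(C)OCC[C@](C)(OOC(C)(C)OC)C[C@](C)(O)CO | intermediate
15 | (2S,4S)-2-hydroxy-6-[(2-methoxypropan-2-yl)oxy]-4-[(2-methoxypropan-2-yl)peroxy]-2,4-dimethylhexanal | COC(C)(C)OCC[C@](C)(OOC(C)(C)OC)C[C@](C)(O)C=O | intermediate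
16 | (2S,4S)-4-hydroperoxy-2,6-dihydroxy-2,4-dimethylhexanal | OCC[C@](C)(OO)C[C@](C)(O)C=O | intermediate
17 | (4S,6S)-6-(2-hydroxyethyl)-4,6-dimethyl-1,2-dioxane-3,4-diol (C3 epimers) | OCC[C@@]1(C)C[C@](C)(O)C(O)OO1 | intermediate
18 | (4S,6S)-6-(2-hydroxyethyl)-3-methoxy-4,6-dimethyl-1,2-dioxan-4-ol (C3 epimers) | COC1OO[C@@](C)(CCO)C[C@]1(C)O | intermediate
19 | (4S,6S)-6-{2-[(tert-butyldiphenylsilyl)oxy]ethyl}-3-methoxy-4,6-dimethyl-1,2-dioxan-4-ol (C3 epimers) | COC1OO[C@@](C)(CCO[Si](c2ccccc2)(c2ccccc2)C(C)(C)C)C[C@]1(C)O | intermediate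
20 | (4S,6S)-6-{2-[(tert-butyldiphenylsilyl)oxy]ethyl}-3-methoxy-4,6-dimethyl-1,2-dioxan-4-yl acetate (C3 epimers) | COC1OO[C@@](C)(CCO[Si](c2ccccc2)(c2ccccc2)C(C)(C)C)C[C@]1(C)OC(C)=O | intermediate
21 | lithium enolate of acetate 20 | [Li+].COC1OO[C@@](C)(CCO[Si](c2ccccc2)(c2ccccc2)C(C)(C)C)C[C@]1(C)OC(=C)[O-] | intermediate
22 | (4S,6S)-4-({1-[(tert-butyldimethylsilyl)oxy]ethenyl}oxy)-6-{2-[(tert-butyldiphenylsilyl)oxy]ethyl}-3-methoxy-4,6-dimethyl-1,2-dioxane (C3 epimers) | COC1OO[C@@](C)(CCO[Si](c2ccccc2)(c2ccccc2)C(C)(C)C)C[C@]1(C)OC(=C)O[Si](C)(C)C(C)(C)C | intermediate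
23 | (4S,6S)-C3 peroxycarbenium triflate derived from 22 | [CH+]1OO[C@@](C)(CCO[Si](c2ccccc2)(c2ccccc2)C(C)(C)C)C[C@]1(C)OC(=C)O[Si](C)(C)C(C)(C)C.[O-]S(=O)(=O)C(F)(F)F | intermediate
24 | (3S,4S,6S)-peroxylactone, cis-fused at C3–C4, 4,6-dimethyl, 6-[2-(tert-butyldiphenylsilyloxy)ethyl] | CC(C)(C)[Si](c1ccccc1)(c1ccccc1)OCC[C@@]1(C)C[C@]2(C)OC(=O)C[C@@H]2OO1 | intermediate
25 | (3S,4S,6S)-peroxylactone, 6-(2-hydroxyethyl) | OCC[C@@]1(C)C[C@]2(C)OC(=O)C[C@@H]2OO1 | intermediate
26 | (3S,4S,6R)-peroxylactone, 6-(2-oxoethyl) (C8 aldehyde) | O=CC[C@@]1(C)C[C@]2(C)OC(=O)C[C@@H]2OO1 | intermediate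
27 | 7-bromoheptan-1-ol | OCCCCCCCBr | starting material
28 | 7-bromoheptanal | O=CCCCCCCBr | intermediate
29 | 7-bromo-1,1-dimethoxyheptane | COC(OC)CCCCCCBr | intermediate
30 | (7,7-dimethoxyheptyl)triphenylphosphonium bromide | COC(OC)CCCCCC[P+](c1ccccc1)(c1ccccc1)c1ccccc1.[Br-] | intermediate
31 | (7,7-dimethoxyheptylidene)triphenylphosphorane | COC(OC)CCCCCC=P(c1ccccc1)(c1ccccc1)c1ccccc1 | intermediate
32 | (3S,4S,6S)-peroxylactone, 6-[(2Z)-9,9-dimethoxynon-2-en-1-yl] (C8=C9 Z, C15 acetal) | COC(OC)CCCCC/C=C\C[C@@]1(C)C[C@]2(C)OC(=O)C[C@@H]2OO1 | intermediate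
33 | (3S,4S,6S)-peroxylactone, 6-(9,9-dimethoxynonyl) | COC(OC)CCCCCCCC[C@@]1(C)C[C@]2(C)OC(=O)C[C@@H]2OO1 | intermediate
34 | (3S,4S,6S)-peroxylactone, 6-(9-oxononyl) (C15 aldehyde) | O=CCCCCCCCC[C@@]1(C)C[C@]2(C)OC(=O)C[C@@H]2OO1 | intermediate
35 | (2E,4E)-hepta-2,4-dienal | CC/C=C/C=C/C=O | starting material
36 | (2E,4E)-hepta-2,4-dien-1-ol | CC/C=C/C=C/CO | intermediate
37 | (2E,4E)-1-bromohepta-2,4-diene | CC/C=C/C=C/CBr | intermediate
38 | diethyl [(2E,4E)-hepta-2,4-dien-1-yl]phosphonate | CC/C=C/C=C/CP(=O)(OCC)OCC | intermediate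
39 | lithiated diethyl [(2E,4E)-hepta-2,4-dien-1-yl]phosphonate | [Li+].CC/C=C/C=C/[CH-]P(=O)(OCC)OCC | intermediate
40 | CNP0229098.1, (3S,4S,6S)-peroxylactone with (9E,11E,13E)-hexadeca-9,11,13-trien-1-yl chain at C6 | CC/C=C/C=C/C=C/CCCCCCCC[C@@]1(C)C[C@]2(C)OC(=O)C[C@@H]2OO1 | target

**Step count and risks**
Total step count: 28. Longest linear sequence: 22 steps (steps 1–18, 22–24 and 28, from (R)-2-methylglycidol); steps 19–21 and 25–27 are side branches.

Steps most likely to fail:

1. Step 16 (bears the label). Ring closure may not keep pace with ionisation: the 5-(enolendo)-exo-trig trajectory may be too strained, so that protodesilylation back to the acetate, intermolecular coupling or endocyclic C3–O2 cleavage take over. Fallback by known chemistry, from 15 back to 25: Z-selective Still–Gennari olefination of aldehyde 15 should give methyl (2Z,4S,6S)-4-hydroxy-8-[(2-methoxypropan-2-yl)oxy]-6-[(2-methoxypropan-2-yl)peroxy]-4,6-dimethyloct-2-enoate F1. PPTS in methanol should lactonise it and remove both methoxypropyl groups to give (5S)-5-[(2S)-2-hydroperoxy-4-hydroxy-2-methylbutyl]-5-methylfuran-2(5H)-one F2. Diethylamine in trifluoroethanol should then bring about 6-exo-trig oxa-Michael addition of the hydroperoxide to the butenolide, the cis fusion being the only strain-free outcome, which gives 25 directly.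

2. Step 8. Partial ionisation of the activated oxetane to a tertiary cation would erode the inversion at C6, adventitious water would return the diol, and the acid formed could strip the silyl ethers. Fallback, from 2 back to 12: 3-bromobut-3-en-1-ol is silylated to 2-bromo-4-[(triethylsilyl)oxy]but-1-ene F3. Its Grignard reagent with catalytic CuI opens epoxide 2 to (2S)-1-[(tert-butyldiphenylsilyl)oxy]-2-methyl-4-methylidene-6-[(triethylsilyl)oxy]hexan-2-ol F4, and TESOTf gives its C4 triethylsilyl ether F5. Mukaiyama–Isayama hydroperoxysilylation (Co(thd)2, O2, Et3SiH) of the 1,1-disubstituted alkene gives the C6 triethylsilyl peroxide F6 as both C6 epimers. PPTS in methanol cleaves the silyl peroxide and the primary silyl ether to give 12 together with its (3R,5S) C6 epimer F7, which is removed by chromatography there or at 18.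

3. Step 28. The dienyl anion may add through its γ- or ε-carbon, the E selectivity at C15=C16 may be incomplete, and lithium alkoxide intermediates may open the peroxylactone by retro-oxa-Michael reaction on warming. Fallback, from 34 to 40: Wittig reaction with (triphenylphosphoranylidene)acetaldehyde under neutral conditions gives the (E)-enal F8 (C15=C16, C17 aldehyde), and a second such reaction gives the (2E,4E)-dienal F9 (C19 aldehyde). 1-Phenyl-1H-tetrazole-5-thiol is alkylated with 1-bromopropane to 1-phenyl-5-(propylsulfanyl)-1H-tetrazole F10 and oxidised (Mo(VI), H2O2) to 1-phenyl-5-(propylsulfonyl)-1H-tetrazole F11. Julia–Kocienski olefination of F9 with pre-metalated F11 (KHMDS, DME, −60 °C), a saturated sulfone meeting a conjugated aldehyde, should install C19=C20 with E geometry and give 40.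

**Further compounds**
F1 | step 16 | methyl (2Z,4S,6S)-4-hydroxy-8-[(2-methoxypropan-2-yl)oxy]-6-[(2-methoxypropan-2-yl)peroxy]-4,6-dimethyloct-2-enoate | COC(=O)/C=C\[C@@](C)(O)C[C@](C)(CCOC(C)(C)OC)OOC(C)(C)OC
F2 | step 16 | (5S)-5-[(2S)-2-hydroperoxy-4-hydroxy-2-methylbutyl]-5-methylfuran-2(5H)-one | OCC[C@](C)(OO)C[C@]1(C)OC(=O)C=C1
F3 | step 8 | 2-bromo-4-[(triethylsilyl)oxy]but-1-ene | C=C(Br)CCO[Si](CC)(CC)CC
F4 | step 8 | (2S)-1-[(tert-butyldiphenylsilyl)oxy]-2-methyl-4-methylidene-6-[(triethylsilyl)oxy]hexan-2-ol | C=C(CCO[Si](CC)(CC)CC)C[C@](C)(O)CO[Si](c1ccccc1)(c1ccccc1)C(C)(C)C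
F5 | step 8 | C4 triethylsilyl ether of F4 | C=C(CCO[Si](CC)(CC)CC)C[C@](C)(O[Si](CC)(CC)CC)CO[Si](c1ccccc1)(c1ccccc1)C(C)(C)C
F6 | step 8 | C6 triethylsilyl peroxide, both C6 epimers, (5S) | CC[Si](CC)(CC)OOC(C)(CCO[Si](CC)(CC)CC)C[C@](C)(O[Si](CC)(CC)CC)CO[Si](c1ccccc1)(c1ccccc1)C(C)(C)C
F7 | step 8 | (3R,5S)-6-[(tert-butyldiphenylsilyl)oxy]-3-hydroperoxy-3,5-dimethyl-5-[(triethylsilyl)oxy]hexan-1-ol (C6 epimer of 12) | OCC[C@@](C)(OO)C[C@](C)(O[Si](CC)(CC)CC)CO[Si](c1ccccc1)(c1ccccc1)C(C)(C)C
F8 | step 28 | (3S,4S,6S)-peroxylactone, 6-[(9E)-11-oxoundec-9-en-1-yl] | O=C/C=C/CCCCCCCC[C@@]1(C)C[C@]2(C)OC(=O)C[C@@H]2OO1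
F9 | step 28 | (3S,4S,6S)-peroxylactone, 6-[(9E,11E)-13-oxotrideca-9,11-dien-1-yl] | O=C/C=C/C=C/CCCCCCCC[C@@]1(C)C[C@]2(C)OC(=O)C[C@@H]2OO1
F10 | step 28 | 1-phenyl-5-(propylsulfanyl)-1H-tetrazole | CCCSc1nnnn1-c1ccccc1
F11 | step 28 | 1-phenyl-5-(propylsulfonyl)-1H-tetrazole | CCCS(=O)(=O)c1nnnn1-c1ccccc1
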